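**Retrosynthetic overview**
1. Target 28 ← Appel inversion at an axial C3 alcohol ← 3-hydroxy-7-ene 24 ← reductive transposition of the tosylhydrazone of the 8-en-7-one 21 (sets H-9 and the 7-ene) ← 7,9-dione 12 plus the C11–C16 lithium reagent 19 from (R)-linalool.
2. Ring B is formed second, by Thorpe–Ziegler closure C8→C9 of keto nitrile 10; ring A is formed first, in the key step, by closing the C5–C10 bond.
3. Key disconnection C5–C10: intramolecular Michael addition of the C10 nitrile anion to C5 of a temporary α,β-unsaturated δ-lactone (8 → 9); the lactone is cut open again in step 7.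
4. Enabling feature: the six-membered lactone ring O–C7(=O)–C6=C5–C4–C3 ties the acceptor carbon C5 to the C3 oxygen stereocentre across the quaternary C4, so the chain C2–C1–C10 can deliver C10 to C5 only on its own ring face (bridged 2-oxabicyclo[3.3.1]nonanone), and C4 leaves no enolisable hydrogen.
5. Order of rings: lactone (metathesis, temporary) → ring A (step 6) → ring B (step 8); C3 is set by iridium catalysis, C5 and C10 are relayed from it in step 6, C9 is relayed in step 16, C13 is bought.

Key step: step 6

Remark: locants C1–C20 are the labdane numbering of the target (C3 = CHBr, C4 = CMe2, C5 = ring-fusion CH, C10 = quaternary ring-fusion carbon, C9 = carbon bearing the side chain, C13 = carbinol carbon).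
Assumption: in step 3 the ligand antipode that gives the (5R) alcohol is the one to use; (R)-SEGPHOS is written.

**Fragment 1 (ring system)**

Step 1
Reactants: 1 propanenitrile; 2 (3-bromopropoxy)(tert-butyl)dimethylsilane
Product: 3 5-[(tert-butyldimethylsilyl)oxy]-2-methylpentanenitrile (racemic)
Conditions: LiN(i-Pr)2, THF, −78 °C; then 2, −78 °C → rt
Reagents that add atoms: none
Why: SN2 alkylation of the α-lithiated nitrile by the primary bromide; the new stereocentre (C10) is racemic and is erased at the carbanion stage in step 6.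

Step 2
Reactants: 3 5-[(tert-butyldimethylsilyl)oxy]-2-methylpentanenitrile
Product: 4 5-hydroxy-2-methylpentanenitrile (racemic)
Conditions: TsOH·H2O (cat.), MeOH, rt
Reagents that add atoms: none
Why: acid-catalysed methanolysis of a primary silyl ether; nothing else in the molecule is acid-labile.

Step 3
Reactants: 4 5-hydroxy-2-methylpentanenitrile; 5 3-methylbuta-1,2-diene
Product: 6 (5R)-5-hydroxy-2,6,6-trimethyloct-7-enenitrile (both C2 epimers)
Conditions: [Ir(cod)Cl]2 (cat.), (R)-SEGPHOS (cat.), 4-cyano-3-nitrobenzoic acid (cat.), Cs2CO3 (cat.), toluene, 60 °C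
Reagents that add atoms: none
Why: iridium-catalysed carbonyl reverse prenylation from the alcohol oxidation level (hydrogen auto-transfer): the alcohol is dehydrogenated, the allene is hydrometalated to a 1,1-dimethylallyl iridium species that adds through its substituted terminus, and the chiral ligand sets the carbinol centre (C3 of the target) as R.

Step 4
Reactants: 6 (5R)-5-hydroxy-2,6,6-trimethyloct-7-enenitrile
Product: 7 (4R)-7-cyano-3,3-dimethyloct-1-en-4-yl prop-2-enoate
Conditions: acryloyl chloride, i-Pr2NEt, DMAP (cat.), CH2Cl2, 0 °C → rt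
Reagents that add atoms: acryloyl chloride C=CC(Cl)=O
Why: DMAP-catalysed acylation of the hindered secondary alcohol; the stereocentre is not touched.

Step 5
Reactants: 7 (4R)-7-cyano-3,3-dimethyloct-1-en-4-yl prop-2-enoate
Product: 8 4-[(2R)-3,3-dimethyl-6-oxo-3,6-dihydro-2H-pyran-2-yl]-2-methylbutanenitrile (both epimers at the nitrile-bearing carbon)
Conditions: second-generation Grubbs catalyst (cat.), toluene, 80 °C
Reagents that add atoms: none
Why: ring-closing metathesis of the acrylate with the vinyl group gives the α,β-unsaturated δ-lactone, helped by the gem-dimethyl group and driven by loss of ethene.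

Step 6
Reactants: 8 4-[(2R)-3,3-dimethyl-6-oxo-3,6-dihydro-2H-pyran-2-yl]-2-methylbutanenitrile
Product: 9 (1R,5S,6R)-6,9,9-trimethyl-3-oxo-2-oxabicyclo[3.3.1]nonane-6-carbonitrile (cyano group on the face opposite to the lactone bridge)
Conditions: KN(SiMe3)2, THF, −78 → 0 °C; AcOH quench
Reagents that add atoms: none
Why: KN(SiMe3)2 removes the only acidic C–H (alpha to the nitrile, so both C10 epimers of 8 converge; the lactone has no gamma-hydrogen because C4 is quaternary) and the tertiary nitrile-stabilised carbanion adds to C5, the beta-carbon of the unsaturated lactone, an intramolecular Michael addition of the kind well known for nitrile anions and enoates. Ring A closes in the 6-exo-trig mode (C10 attacks C5, the C5=C6 bond lying outside the new ring) and gives the bridged 2-oxabicyclo[3.3.1]nonan-3-one. C5 is controlled by the tether: the three-atom chain C2–C1–C10 can bridge C3 and C5 of the lactone only on the face that carries it, so C6 ends up cis to the C3 oxygen and H-5 cis to H-3, as the target needs. C10 is controlled by size: in the chair of the new ring one C10 substituent must sit axial and syn to a C4 methyl, and the rod-shaped cyano group takes that place instead of the methyl, which puts the nitrile carbon (the future C9) trans to C6 as the trans-decalin requires; kinetic and thermodynamic preference agree, and because the donor has no second acidic site the adduct cannot drain into a wrong ring closure. The step needs 1,4- over 1,2-addition, which is secured by the soft tertiary nitrile anion with a potassium counter-ion and by the reversibility of carbonyl attack (a 1,2-adduct has no acidic hydrogen that could trap it).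

Step 7
Reactants: 9 (1R,5S,6R)-6,9,9-trimethyl-3-oxo-2-oxabicyclo[3.3.1]nonane-6-carbonitrile
Product: 10 (1R,2S,4R)-4-hydroxy-1,3,3-trimethyl-2-(2-oxobutyl)cyclohexane-1-carbonitrile (in equilibrium with its bridged lactol)
Conditions: EtLi (1.1 equiv), THF, −78 °C; AcOH quench at −78 °C
Reagents that add atoms: ethyllithium [Li]CC
Why: single 1,2-addition of the organolithium to the lactone, whose bridged lithium hemiketal survives at −78 °C until the quench, opens the temporary ring to the ethyl ketone (C7, C8, C17) and frees the C3 hydroxyl; the hindered tertiary nitrile does not react at this temperature.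

Step 8
Reactants: 10 (1R,2S,4R)-4-hydroxy-1,3,3-trimethyl-2-(2-oxobutyl)cyclohexane-1-carbonitrile
Product: 12 6-hydroxy-2,5,5,8a-tetramethylhexahydronaphthalene-1,3(2H,4H)-dione (trans-fused; 6-OH cis to the 8a-methyl), via enaminone 11 (not isolated)
Conditions: KOt-Bu (2.2 equiv), THF/t-BuOH, rt; then 2 M HCl, THF, 50 °C
Reagents that add atoms: water O
Why: Thorpe–Ziegler cyclisation: after the freed ring A has flipped to the chair with both arms equatorial, the C8 enolate of the ethyl ketone adds to the nitrile (6-exo-dig) and closes ring B trans-fused, a fusion already fixed in step 6, and aqueous acid hydrolyses the vinylogous amide to the 1,3-dione.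

Step 9
Reactants: 12 6-hydroxy-2,5,5,8a-tetramethylhexahydronaphthalene-1,3(2H,4H)-dione
Product: 13 6-hydroxy-3-(2-methylpropoxy)-2,5,5,8a-tetramethyl-4a,5,6,7,8,8a-hexahydronaphthalen-1(4H)-one
Conditions: i-BuOH, TsOH·H2O (cat.), benzene, reflux, Dean–Stark
Reagents that add atoms: 2-methylpropan-1-ol CC(C)CO
Why: acid-catalysed enol etherification of the 1,3-dione under equilibrating conditions places the alkoxy group on C7, the carbonyl remote from the quaternary C10, as is usual for 4,4-disubstituted cyclohexane-1,3-diones.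

**Fragment 2 (side chain)**

Step 10
Reactants: 14 (R)-linalool, (3R)-3,7-dimethylocta-1,6-dien-3-ol
Product: 15 (5R)-5-ethenyl-5-methyloxolan-2-ol (lactol of (4R)-4-hydroxy-4-methylhex-5-enal; both anomers)
Conditions: O3 (1.0 equiv), CH2Cl2/MeOH, −78 °C; then Me2S
Reagents that add atoms: ozone O=[O+][O-]
Why: chemoselective ozonolysis of the electron-rich trisubstituted alkene in the presence of the monosubstituted vinyl group; the C13 stereocentre comes unchanged from the starting material.

Step 11
Reactants: 15 (5R)-5-ethenyl-5-methyloxolan-2-ol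
Product: 16 (3R)-5-iodo-3-methylpent-1-en-3-yl formate
Conditions: PhI(OAc)2, I2, CH2Cl2, visible light, rt
Reagents that add atoms: iodine II
Why: hypoiodite reaction of the lactol: the anomeric alkoxy radical undergoes β-fragmentation of the C2–C3 bond, the primary radical is trapped by iodine and the ring oxygen is left as a formate, which shortens the chain by one carbon to the C11–C16 unit.

Step 12
Reactants: 16 (3R)-5-iodo-3-methylpent-1-en-3-yl formate
Product: 17 (3R)-5-iodo-3-methylpent-1-en-3-ol
Conditions: K2CO3 (cat.), MeOH, 0 °C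
Reagents that add atoms: none
Why: transesterification of the formate, which is fast at 0 °C where the alkoxide does not displace the γ-iodide.

Step 13
Reactants: 17 (3R)-5-iodo-3-methylpent-1-en-3-ol
Product: 18 triethyl{[(3R)-5-iodo-3-methylpent-1-en-3-yl]oxy}silane
Conditions: Et3SiOTf, 2,6-lutidine, CH2Cl2, −78 → 0 °C
Reagents that add atoms: triethylsilyl trifluoromethanesulfonate CC[Si](CC)(CC)OS(=O)(=O)C(F)(F)F
Why: silylation of the tertiary alcohol with the silyl triflate; the ether must survive organolithium formation and the later Appel step.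

**Union and endgame**

Step 14
Reactants: 13 6-hydroxy-3-(2-methylpropoxy)-2,5,5,8a-tetramethyl-4a,5,6,7,8,8a-hexahydronaphthalen-1(4H)-one; 18 triethyl{[(3R)-5-iodo-3-methylpent-1-en-3-yl]oxy}silane
Product: 21 7-hydroxy-3,4a,8,8-tetramethyl-4-{(3R)-3-methyl-3-[(triethylsilyl)oxy]pent-4-en-1-yl}-4a,5,6,7,8,8a-hexahydronaphthalen-2(1H)-one (8-en-7-one in labdane numbering), via organolithium 19 (not isolated), via carbinol adduct 20 (not isolated)
Conditions: 18, t-BuLi (2.0 equiv), Et2O, −78 °C; added to 13 pretreated with LiN(SiMe3)2 (1.0 equiv), THF, −78 → −20 °C; then 1 M HCl, THF, 0 °C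
Reagents that add atoms: water O
Why: Stork–Danheiser transposition: iodine–lithium exchange, 1,2-addition of the primary organolithium to the C9 carbonyl of the vinylogous ester (the C3 hydroxyl being masked as its lithium alkoxide), and acid-induced loss of water and isobutanol give the 8-en-7-one with the side chain on C9.

Step 15
Reactants: 21 the 8-en-7-one
Product: 22 the 4-methylbenzenesulfonohydrazone of 21 at C7
Conditions: TsNHNH2, EtOH, 50 °C
Reagents that add atoms: 4-methylbenzenesulfonohydrazide Cc1ccc(cc1)S(=O)(=O)NN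
Why: condensation of the unhindered enone carbonyl with the sulfonyl hydrazide; no stereocentre is formed.

Step 16
Reactants: 22 the tosylhydrazone of 21
Product: 24 1,1,4a,6-tetramethyl-5-{(3R)-3-methyl-3-[(triethylsilyl)oxy]pent-4-en-1-yl}-1,2,3,4,4a,5,8,8a-octahydronaphthalen-2-ol (7-ene; OH cis and H-9 cis to the C10 methyl), via allylic diazene 23 (not isolated)
Conditions: catecholborane (3 equiv), CHCl3, 0 °C; then NaOAc·3H2O, 60 °C
Reagents that add atoms: none
Why: reduction of the α,β-unsaturated tosylhydrazone with alkene transposition: hydride adds to C7 from the face opposite to the axial C10 methyl, so that after acetate-induced loss of sulfinate the diazene nitrogen is cis to that methyl and transfers its hydrogen suprafacially to C9 in a retro-ene loss of N2, which sets H-9 cis to the C10 methyl and moves the double bond to C7=C8 (the behaviour known for steroidal 4-en-3-one tosylhydrazones).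

Step 17
Reactants: 24 the equatorial C3 alcohol
Product: 25 1,1,4a,6-tetramethyl-5-{(3R)-3-methyl-3-[(triethylsilyl)oxy]pent-4-en-1-yl}-3,4,4a,5,8,8a-hexahydronaphthalen-2(1H)-one (3-ketone)
Conditions: Dess–Martin periodinane, CH2Cl2, rt
Reagents that add atoms: none
Why: Dess–Martin oxidation of the secondary alcohol, which leaves both alkenes and the tertiary silyl ether alone.

Step 18
Reactants: 25 the 3-ketone
Product: 26 the C3 epimer of 24 (axial alcohol; OH trans to the C10 methyl)
Conditions: LiBH(s-Bu)3, THF, −78 °C; then H2O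
Reagents that add atoms: none
Why: the bulky trialkylborohydride attacks the 4,4-dimethyl ketone along the equatorial trajectory and gives the axial alcohol, the usual outcome for 4,4-dimethyl-3-ketones of trans-decalins.

Step 19
Reactants: 26 the axial C3 alcohol
Product: 27 triethyl{[(3R)-5-[(1S,4aS,6R,8aS)-6-bromo-2,5,5,8a-tetramethyl-1,4,4a,5,6,7,8,8a-octahydronaphthalen-1-yl]-3-methylpent-1-en-3-yl]oxy}silane
Conditions: CBr4, PPh3, toluene, 0 → 60 °C
Reagents that add atoms: tetrabromomethane BrC(Br)(Br)Br
Why: Appel reaction: bromide displaces the axial oxyphosphonium group with inversion along the unhindered equatorial trajectory, so bromine ends up equatorial and cis to the C10 methyl.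

Step 20
Reactants: 27 the silyl ether of the target
Product: 28 (3R)-5-[(1S,4aS,6R,8aS)-6-bromo-2,5,5,8a-tetramethyl-1,4,4a,5,6,7,8,8a-octahydronaphthalen-1-yl]-3-methylpent-1-en-3-ol (target)
Conditions: HF·pyridine, pyridine, THF, 0 °C → rt
Reagents that add atoms: none
Why: buffered fluoride cleavage of the tertiary triethylsilyl ether, which touches neither the equatorial secondary bromide nor the tertiary allylic alcohol.

**Compound list**
1 | propanenitrile | CCC#N | starting material
2 | (3-bromopropoxy)(tert-butyl)dimethylsilane | BrCCCO[Si](C)(C)C(C)(C)C | starting material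
3 | 5-[(tert-butyldimethylsilyl)oxy]-2-methylpentanenitrile (racemic) | N#CC(C)CCCO[Si](C)(C)C(C)(C)C | intermediate
4 | 5-hydroxy-2-methylpentanenitrile (racemic) | N#CC(C)CCCO | intermediate
5 | 3-methylbuta-1,2-diene | C=C=C(C)C | starting material
6 | (5R)-5-hydroxy-2,6,6-trimethyloct-7-enenitrile (C2 epimers) | N#CC(C)CC[C@@H](O)C(C)(C)C=C | intermediate
7 | (4R)-7-cyano-3,3-dimethyloct-1-en-4-yl prop-2-enoate | N#CC(C)CC[C@@H](OC(=O)C=C)C(C)(C)C=C | intermediate
8 | 4-[(2R)-3,3-dimethyl-6-oxo-3,6-dihydro-2H-pyran-2-yl]-2-methylbutanenitrile | N#CC(C)CC[C@H]1OC(=O)C=CC1(C)C | intermediate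
9 | (1R,5S,6R)-6,9,9-trimethyl-3-oxo-2-oxabicyclo[3.3.1]nonane-6-carbonitrile | O=C1C[C@@H]2C(C)(C)[C@H](O1)CC[C@@]2(C)C#N | intermediate
10 | (1R,2S,4R)-4-hydroxy-1,3,3-trimethyl-2-(2-oxobutyl)cyclohexane-1-carbonitrile | CCC(=O)C[C@@H]1C(C)(C)[C@H](O)CC[C@@]1(C)C#N | intermediate
11 | enaminone: 4-amino-7-hydroxy-3,4a,8,8-tetramethyl-4a,5,6,7,8,8a-hexahydronaphthalen-2(1H)-one (trans-fused; not isolated) | NC1=C(C)C(=O)C[C@@H]2C(C)(C)[C@H](O)CC[C@]21C | intermediate
12 | 6-hydroxy-2,5,5,8a-tetramethylhexahydronaphthalene-1,3(2H,4H)-dione (trans-fused; 6-OH cis to 8a-methyl; C2 epimers and enol forms) | O=C1C(C)C(=O)C[C@@H]2C(C)(C)[C@H](O)CC[C@]21C | intermediate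
13 | 6-hydroxy-3-(2-methylpropoxy)-2,5,5,8a-tetramethyl-4a,5,6,7,8,8a-hexahydronaphthalen-1(4H)-one | O=C1C(C)=C(OCC(C)C)C[C@@H]2C(C)(C)[C@H](O)CC[C@]21C | intermediate
14 | (R)-linalool, (3R)-3,7-dimethylocta-1,6-dien-3-ol | C=C[C@](C)(O)CCC=C(C)C | starting material
15 | (5R)-5-ethenyl-5-methyloxolan-2-ol (both anomers) | C=C[C@@]1(C)CCC(O)O1 | intermediate
16 | (3R)-5-iodo-3-methylpent-1-en-3-yl formate | C=C[C@](C)(OC=O)CCI | intermediate
17 | (3R)-5-iodo-3-methylpent-1-en-3-ol | C=C[C@](C)(O)CCI | intermediate
18 | triethyl{[(3R)-5-iodo-3-methylpent-1-en-3-yl]oxy}silane | C=C[C@](C)(O[Si](CC)(CC)CC)CCI | intermediate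
19 | {(3R)-3-methyl-3-[(triethylsilyl)oxy]pent-4-en-1-yl}lithium (not isolated) | C=C[C@](C)(O[Si](CC)(CC)CC)CC[Li] | intermediate
20 | carbinol adduct: C9 tertiary alcohol from 19 and 13, enol ether still in place (not isolated; C9 configuration open) | C=C[C@](C)(O[Si](CC)(CC)CC)CCC1(O)C(C)=C(OCC(C)C)C[C@@H]2C(C)(C)[C@H](O)CC[C@]21C | intermediate
21 | 7-hydroxy-3,4a,8,8-tetramethyl-4-{(3R)-3-methyl-3-[(triethylsilyl)oxy]pent-4-en-1-yl}-4a,5,6,7,8,8a-hexahydronaphthalen-2(1H)-one (trans-fused; OH cis to the angular methyl) | C=C[C@](C)(O[Si](CC)(CC)CC)CCC1=C(C)C(=O)C[C@@H]2C(C)(C)[C@H](O)CC[C@]21C | intermediate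
22 | 4-methylbenzenesulfonohydrazone of 21 | C=C[C@](C)(O[Si](CC)(CC)CC)CCC1=C(C)C(=NNS(=O)(=O)c3ccc(C)cc3)C[C@@H]2C(C)(C)[C@H](O)CC[C@]21C | intermediate
23 | allylic diazene at C7, nitrogen cis to the C10 methyl (not isolated) | C=C[C@](C)(O[Si](CC)(CC)CC)CCC1=C(C)[C@H](N=N)C[C@@H]2C(C)(C)[C@H](O)CC[C@]21C | intermediate
24 | 1,1,4a,6-tetramethyl-5-{(3R)-3-methyl-3-[(triethylsilyl)oxy]pent-4-en-1-yl}-1,2,3,4,4a,5,8,8a-octahydronaphthalen-2-ol (equatorial OH, cis to the angular methyl) | C=C[C@](C)(O[Si](CC)(CC)CC)CC[C@H]1C(C)=CC[C@@H]2C(C)(C)[C@H](O)CC[C@]21C | intermediate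
25 | 1,1,4a,6-tetramethyl-5-{(3R)-3-methyl-3-[(triethylsilyl)oxy]pent-4-en-1-yl}-3,4,4a,5,8,8a-hexahydronaphthalen-2(1H)-one | C=C[C@](C)(O[Si](CC)(CC)CC)CC[C@H]1C(C)=CC[C@@H]2C(C)(C)C(=O)CC[C@]21C | intermediate
26 | C2 epimer of 24 (axial OH, trans to the angular methyl) | C=C[C@](C)(O[Si](CC)(CC)CC)CC[C@H]1C(C)=CC[C@@H]2C(C)(C)[C@@H](O)CC[C@]21C | intermediate
27 | triethyl{[(3R)-5-[(1S,4aS,6R,8aS)-6-bromo-2,5,5,8a-tetramethyl-1,4,4a,5,6,7,8,8a-octahydronaphthalen-1-yl]-3-methylpent-1-en-3-yl]oxy}silane | C=C[C@](C)(O[Si](CC)(CC)CC)CC[C@H]1C(C)=CC[C@@H]2C(C)(C)[C@H](Br)CC[C@]21C | intermediate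
28 | (3R)-5-[(1S,4aS,6R,8aS)-6-bromo-2,5,5,8a-tetramethyl-1,4,4a,5,6,7,8,8a-octahydronaphthalen-1-yl]-3-methylpent-1-en-3-ol | C=C[C@](C)(O)CC[C@H]1C(C)=CC[C@@H]2C(C)(C)[C@H](Br)CC[C@]21C | target

**Totals**
Total step count: 20. Longest linear sequence: 16 steps (steps 1–9 and 14–20).

**Steps most likely to fail**

Step 6 (key step). The hindered nitrile anion may attack the lactone carbonyl, or be quenched by proton transfer, faster than it closes the congested C5–C10 bond. The fallback sets out from 8. The nitrile is converted with LiN(i-Pr)2 and t-BuMe2SiCl into the N-(tert-butyldimethylsilyl) ketene imine of lactone 8 F1, a neutral nucleophile. Ring A is then closed in the Mukaiyama–Michael mode with TiCl4 at low temperature, the Lewis acid activating the lactone instead of a base activating the donor. The tether argument for C5 and the size argument for C10 are unchanged, and the route is rejoined at 9.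

Step 19. The activated axial neopentyl oxygen may ionise, with methyl migration from C4 or elimination to the 2-ene, instead of undergoing backside substitution. The fallback sets out from 26. The alcohol is converted with Tf2O and pyridine at low temperature into the axial C3 trifluoromethanesulfonate of 26 F2. This is displaced in a separate step by Bu4NBr in toluene, an SN2 reaction of unsolvated bromide on a preformed sulfonate. The route is rejoined at 27.

Step 16. Hydride delivery to the hydrazone may show poor facial selectivity, which would give a mixture of C9 epimers. The fallback sets out from 21. Reduction with NaBH4 and CeCl3·7H2O (1,2-reduction, hydride anti to the C10 methyl) gives the allylic alcohol with 7-OH cis to the C10 methyl F3. A Mitsunobu reaction with 4-nitrobenzoic acid gives the C7-inverted 4-nitrobenzoate F4, and K2CO3 in MeOH gives the epimeric allylic alcohol with 7-OH trans to the C10 methyl F5. A second Mitsunobu reaction, with 2-nitrobenzenesulfonohydrazide, proceeds with inversion and places nitrogen cis to the C10 methyl. This gives the same allylic diazene 23 with a defined configuration, and loss of N2 rejoins the route at 24.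

Further compounds
F1 | step 6 | N-(tert-butyldimethylsilyl) ketene imine of lactone 8 | CC(=C=N[Si](C)(C)C(C)(C)C)CC[C@H]1OC(=O)C=CC1(C)C
F2 | step 19 | axial C3 trifluoromethanesulfonate of 26 | C=C[C@](C)(O[Si](CC)(CC)CC)CC[C@H]1C(C)=CC[C@@H]2C(C)(C)[C@@H](OS(=O)(=O)C(F)(F)F)CC[C@]21C
F3 | step 16 | allylic alcohol from 21 with 7-OH cis to the C10 methyl | C=C[C@](C)(O[Si](CC)(CC)CC)CCC1=C(C)[C@H](O)C[C@@H]2C(C)(C)[C@H](O)CC[C@]21C
F4 | step 16 | C7-inverted 4-nitrobenzoate | C=C[C@](C)(O[Si](CC)(CC)CC)CCC1=C(C)[C@@H](OC(=O)c3ccc(cc3)[N+](=O)[O-])C[C@@H]2C(C)(C)[C@H](O)CC[C@]21C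
F5 | step 16 | epimeric allylic alcohol with 7-OH trans to the C10 methyl | C=C[C@](C)(O[Si](CC)(CC)CC)CCC1=C(C)[C@@H](O)C[C@@H]2C(C)(C)[C@H](O)CC[C@]21C
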